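**Plan**

1. Numbering: ring carbons C1 and C5–C10. C6–O and C7–C11(=C13)–C12(=O) form the lactone, C8 bears OH, C10 the methyl C14, C1 the tertiary OH and the crotonoyl chain C2–C4/C15, C5 the angelate.
2. Retrosynthesis cuts, in order: the C13 methylene (masked as CH2NMe2), C2–C3, the angelate ester, C10–C14 and the lactone C12–O bond; then the ether bond O(C6)–C10, absent from the target, is put back; then C7–C11; last, C5–C6 and C1–C10 together.
3. Enabling feature: the ring carbons C6–C7–C8–C9–C10 carry oxygen at C6 and C8, and C6 and C10 are 1,5-related. With the C6 oxygen tied to C10 they are the ring atoms of a 4-methoxy-3-oxidopyrylium, so C1–C5 can come from an alkyne in one [5+2] cycloaddition that gives the carbocycle as an 8-oxabicyclo[3.2.1]octane.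
4. Forward: pyrylium salt → [5+2] (seven-membered carbocycle and oxolane bridge at once) → ester enolate onto the C7 ketone, C8 ketone unveiled, C7 deoxygenated → C1/C5 diol → base-induced bridge opening with lactonisation → angelate → C10 methyl → C8 carbinol → crotonoyl chain → exocyclic methylene.
5. Stereochemistry: the bicycle fixes C7 (equatorial chain), C1 (exo dihydroxylation) and C5 (hydroxyl-directed reduction) relative to bridgehead C6. After ring opening the C1 alkoxide delivers the C10 methyl and a bulky hydride sets C8. The absolute configuration comes from a lipase-catalysed kinetic resolution of diol 14.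

Key step: step 3

Remark: 7 and 9–14 are racemic; their SMILES show the enantiomer that is carried on from 15.
Remark: C11 is formed in step 4 as a mixture of epimers and is left undefined in the SMILES of 9–17, 19–22 and 24–26 (as is C2 in 24); both centres become trigonal before the end.
Remark: 3-hydroxy-4H-pyran-4-one (4) and (E)-1-bromoprop-1-ene (23) are taken as commercial.

**Route**

Step 1
Reactants: 1 propiolic acid; 2 N,O-dimethylhydroxylamine hydrochloride
Product: 3 N-methoxy-N-methylprop-2-ynamide
Conditions: DCC, Et3N, CH2Cl2, −10 to 20 °C
Reagents that add atoms: none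
Why: Carbodiimide-mediated amide coupling of the acid with the liberated hydroxylamine should give the N-methoxy-N-methylamide with the alkyne intact at low temperature; no stereocentre is formed.

Step 2
Reactants: 4 3-hydroxy-4H-pyran-4-one
Product: 5 3-hydroxy-4-methoxypyrylium trifluoromethanesulfonate
Conditions: MeOTf (1.2 equiv), CH2Cl2, 40 °C
Reagents that add atoms: methyl trifluoromethanesulfonate COS(=O)(=O)C(F)(F)F
Why: O-Alkylation of the pyranone carbonyl oxygen, its most nucleophilic site, by methyl triflate should give the aromatic 4-methoxypyrylium salt that is the ylide precursor; no stereocentre is formed.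

Step 3
Reactants: 5 3-hydroxy-4-methoxypyrylium trifluoromethanesulfonate; 3 N-methoxy-N-methylprop-2-ynamide
Product: 7 racemic N,3-dimethoxy-N-methyl-2-oxo-8-oxabicyclo[3.2.1]octa-3,6-diene-6-carboxamide (ether bridge between C6 and C10; C7 ketone; C8 methoxy enol ether C8=C9; C1=C5 alkene carrying the amide on C1), via 4-methoxy-3-oxidopyrylium ylide 6 (not isolated)
Conditions: PhNMe2 (1.2 equiv), 3 (5 equiv), CH2Cl2, 100 °C, sealed tube
Reagents that add atoms: none
Why: Deprotonation of 5 gives the ylide 6, whose ring carbons C2–C6 (future C6–C10) form a five-atom, four-π-electron unit that adds suprafacially through the two carbons flanking the ring oxygen to the alkyne in a concerted thermal [5+2] (π4s+π2s) cycloaddition, creating C5–C6 and C1–C10 together. The closest known reaction type is the oxidopyrylium–alkyne [5+2] cycloaddition of 4-methoxy-3-oxidopyrylium ylides made from 3-hydroxy-4-pyranones and methyl triflate, which is used with propiolates and ynones as a route to troponoids. Both new rings, the seven-membered carbocycle (C1, C5–C10) and the oxolane (O, C6, C5, C1, C10), close in this one intermolecular cycloaddition and not by a separate exo or endo ring closure. The bridgeheads C6 and C10 are the only new stereocentres; suprafacial addition to one face of the planar ylide makes them cis across the oxygen bridge, and the adduct is racemic because neither partner is chiral. The selectivity needed is regiochemical (amide-bearing alkyne carbon to C10): the ylide carbon next to the oxido carbon (future C6) is the nucleophilic, enolate-like terminus and should bond to the electrophilic β-carbon of the ynamide, no steric effect opposes this because both termini are unsubstituted CH groups, and excess alkyne keeps self-reaction of the ylide in check.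

Step 4
Reactants: 7 racemic cycloadduct; 8 methyl 3-(dimethylamino)propanoate
Product: 10 racemic α-ketol (C7 tertiary hydroxyl and C7–CH(CH2NMe2)CO2Me, C8 ketone, C9 methylene, C1=C5 enamide kept), via tertiary carbinol enol ether 9 (not isolated)
Conditions: 8, LiN(i-Pr)2, THF, −78 °C; then 7, −78 °C; then 1 M HCl, THF, 0 °C; NaHCO3 work-up
Reagents that add atoms: water O
Why: Kinetic 1,2-addition of the lithium ester enolate (aldol-type addition) to the C7 ketone, the most electrophilic carbonyl of 7, is followed on acidic work-up by hydrolysis of the now unconjugated enol ether to the C8 ketone; the enolate should enter from the exo face (side of the oxygen bridge), but the C7 carbinol centre is removed in step 5 and C11 is left as a mixture.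

Step 5
Reactants: 10 racemic α-ketol
Product: 11 racemic ketone (C7–H with the CH(CH2NMe2)CO2Me chain equatorial, trans to the oxygen bridge; C8 ketone)
Conditions: SmI2 (2.5 equiv), THF/MeOH, −78 °C
Reagents that add atoms: none
Why: Reductive cleavage of the α-hydroxy ketone by samarium diiodide (two electron transfers, loss of the C7 hydroxyl, protonation of the samarium enolate) should give the C7–H ketone, and protonation from the open exo face or later equilibration places the chain equatorial, which is the C7 configuration of the target.

Step 6
Reactants: 11 racemic ketone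
Product: 12 racemic exo,exo-diol (tertiary C1–OH and secondary C5–OH both on the side of the oxygen bridge)
Conditions: OsO4 (5 mol %), N-methylmorpholine N-oxide, acetone/H2O, 20 °C
Reagents that add atoms: N-methylmorpholine N-oxide C[N+]1([O-])CCOCC1; water O
Why: Upjohn dihydroxylation (syn addition) of the only alkene should occur on the exo face of the two-carbon bridge because the endo face is covered by the three-carbon bridge, which sets the C1 hydroxyl on the face it has in the target and gives C5–OH as the exo epimer.

Step 7
Reactants: 12 racemic exo,exo-diol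
Product: 13 racemic α-hydroxy β-keto amide (C5 ketone, C1–OH exo)
Conditions: SO3·pyridine, DMSO, i-Pr2NEt, CH2Cl2, 0 °C
Reagents that add atoms: none
Why: Parikh–Doering oxidation converts the secondary C5 alcohol into the ketone while the tertiary C1 alcohol cannot react, and activated DMSO avoids glycol cleavage and tolerates the tertiary amine; the C5 centre is erased for re-setting in step 8.

Step 8
Reactants: 13 racemic α-hydroxy β-keto amide
Product: 14 racemic trans-diol (C1–OH exo, C5–OH endo; C8 ketone untouched)
Conditions: Me4NBH(OAc)3, MeCN/AcOH, −20 °C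
Reagents that add atoms: none
Why: Hydroxyl-directed triacetoxyborohydride reduction (Evans–Saksena type): the C1 hydroxyl binds boron and delivers hydride intramolecularly to the C5 carbonyl from its own exo face, giving the endo C5 alcohol of the target, while the C8 ketone has no neighbouring hydroxyl and is not reduced by this weak hydride.

Step 9
Reactants: 14 racemic trans-diol
Product: 15 trans-diol as the single enantiomer drawn
Conditions: lipase from Burkholderia cepacia (serine hydrolase, immobilised), vinyl acetate, t-BuOMe, 35 °C, taken beyond half conversion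
Reagents that add atoms: none
Why: Lipase-catalysed kinetic resolution by enantioselective acyl transfer: the empirical size rule for lipases, applied to the C5 carbinol with quaternary C1 as the large and bridgehead C6 as the medium group, predicts that the enantiomer of 15 is acetylated, so that 15 should remain as the free diol in high enantiomeric purity once the reaction has passed half conversion; no stereocentre is formed or changed.

Step 10
Reactants: 15 enantiopure trans-diol
Product: 17 enone lactone (trans-fused γ-lactone C6–O–C12; C8 ketone conjugated with C9=C10; free C1–OH and C5–OH), via ring-opened hydroxy enone ester 16 (not isolated)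
Conditions: LiN(SiMe3)2 (3.3 equiv), THF, −78 to 0 °C; AcOH quench
Reagents that add atoms: none
Why: E1cB β-elimination from the kinetic C9 enolate of the C8 ketone (retro-oxa-Michael opening, the known base-induced opening of 8-oxabicyclo[3.2.1]octan-3-ones) should cleave O–C10 and free the C6 alkoxide, which lactonises onto the methyl ester (5-exo-trig) to the trans-fused lactone with C6 and C7 unchanged; no stereocentre is formed, and kinetic deprotonation of the less substituted α-carbon disfavours the unwanted C7-side elimination.

Step 11
Reactants: 17 enone lactone; 18 angelic acid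
Product: 19 C5 angelate of 17
Conditions: 18, 2,4,6-trichlorobenzoyl chloride, Et3N, toluene, 20 °C; then 17, 75 °C
Reagents that add atoms: none
Why: Yamaguchi esterification through the mixed anhydride should acylate the only secondary hydroxyl (C5) without a base strong enough to isomerise the (Z)-2-methylbut-2-enoyl group to the tiglate, the tertiary C1 hydroxyl being too hindered to react; no stereocentre changes.

Step 12
Reactants: 19 angelate enone
Product: 20 C10-methyl ketone (methyl cis to the C1 hydroxyl, C9 methylene, C8 ketone)
Conditions: AlMe3 (5 equiv), CH2Cl2, −78 to 0 °C; aqueous potassium sodium tartrate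
Reagents that add atoms: trimethylaluminium C[Al](C)C
Why: Hydroxyl-directed conjugate methylation: AlMe3 forms the C1 aluminium alkoxide, which passes a methyl group to the adjacent enone β-carbon C10 through a five-membered transition state (as known for γ-hydroxy cyclohexadienones), so the methyl should enter cis to the C1 oxygen as in the target, while lactone, ester and amide are not attacked at low temperature.

Step 13
Reactants: 20 C10-methyl ketone
Product: 21 C8 alcohol (C8–OH cis to the lactone carbon C11)
Conditions: LiBH(s-Bu)3 (L-Selectride), THF, −78 °C; AcOH quench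
Reagents that add atoms: none
Why: Ketone reduction by the bulky trialkylborohydride should occur from the less hindered face anti to the C7–C11 bond (equatorial-type attack, as for 2-substituted cycloalkanones), giving the C8 alcohol cis to C11 as in the target, while lactone, ester and amide are inert at −78 °C.

Step 14
Reactants: 21 C8 alcohol
Product: 22 C2 aldehyde (C1 bears OH and CHO)
Conditions: Cp2Zr(H)Cl (4 equiv), THF, 20 °C
Reagents that add atoms: none
Why: Partial reduction of the N-methoxy-N-methylamide by zirconocene chloride hydride stops at the stable N,O-zirconium aminal, which hydrolyses on work-up to the aldehyde, while lactone, angelate ester and its trisubstituted alkene do not react at a comparable rate; no stereocentre changes.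

Step 15
Reactants: 22 C2 aldehyde; 23 (E)-1-bromoprop-1-ene
Product: 24 allylic alcohol (C2 carbinol epimers, (E)-propenyl group)
Conditions: 23, CrCl2 (6 equiv), NiCl2 (1 mol %), DMF, 20 °C
Reagents that add atoms: none
Why: Nozaki–Hiyama–Kishi reaction: the alkenylchromium reagent formed from the (E)-bromide with retention of geometry should add only to the aldehyde, tolerating lactone, ester and free hydroxyls; the new C2 centre is formed without control and is removed in step 16.

Step 16
Reactants: 24 allylic alcohol
Product: 25 (E)-enone carrying the dimethylaminomethyl group on C11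
Conditions: MnO2 (activated, excess), CH2Cl2, 20 °C
Reagents that add atoms: none
Why: Manganese dioxide oxidises only the allylic C2 alcohol to the (E)-enone and leaves the saturated secondary C8 and tertiary C1 hydroxyls untouched, which removes the C2 stereocentre.

Step 17
Reactants: 25 (E)-enone Mannich base
Product: 27 target CNP0206014.2, via trimethylammonium iodide 26 (not isolated)
Conditions: MeI, MeCN, 20 °C; then aqueous NaHCO3/CH2Cl2, 20 °C
Reagents that add atoms: none
Why: Quaternisation of the Mannich base and E1cB (Hofmann-type) elimination of trimethylamine with mild base should unveil the α-methylene lactone, turning the undefined C11 into the trigonal carbon of the target without touching the enone or the esters.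

**Compound list**

1 | propiolic acid | C#CC(=O)O | starting material
2 | N,O-dimethylhydroxylamine hydrochloride | CNOC.Cl | starting material
3 | N-methoxy-N-methylprop-2-ynamide | C#CC(=O)N(C)OC | intermediate
4 | 3-hydroxy-4H-pyran-4-one (pyromeconic acid) | O=C1C=COC=C1O | starting material
5 | 3-hydroxy-4-methoxypyrylium trifluoromethanesulfonate | COc1cc[o+]cc1O.[O-]S(=O)(=O)C(F)(F)F | intermediate
6 | 4-methoxy-3-oxidopyrylium ylide | COc1cc[o+]cc1[O-] | intermediate (not isolated)
7 | racemic N,3-dimethoxy-N-methyl-2-oxo-8-oxabicyclo[3.2.1]octa-3,6-diene-6-carboxamide | O3[C@@H]2C(=O)C(OC)=C[C@H]3C(C(=O)N(C)OC)=C2 | intermediate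
8 | methyl 3-(dimethylamino)propanoate | CN(C)CCC(=O)OC | starting material
9 | racemic tertiary carbinol enol ether (C7–OH, C7–CH(CH2NMe2)CO2Me, C8 methoxy enol ether; C11 epimers) | O3[C@@H]2[C@](O)(C(CN(C)C)C(=O)OC)C(OC)=C[C@H]3C(C(=O)N(C)OC)=C2 | intermediate (not isolated)
10 | racemic α-ketol (C7–OH, C8 ketone; C11 epimers) | O3[C@@H]2[C@](O)(C(CN(C)C)C(=O)OC)C(=O)C[C@H]3C(C(=O)N(C)OC)=C2 | intermediate
11 | racemic ketone (C7–H, chain equatorial; C8 ketone; C1=C5 enamide) | O3[C@@H]2[C@@H](C(CN(C)C)C(=O)OC)C(=O)C[C@H]3C(C(=O)N(C)OC)=C2 | intermediate
12 | racemic exo,exo-diol (C1–OH and C5–OH on the bridge side) | O3[C@@H]2[C@@H](C(CN(C)C)C(=O)OC)C(=O)C[C@H]3[C@@](O)(C(=O)N(C)OC)[C@@H]2O | intermediate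
13 | racemic α-hydroxy β-keto amide (C5 ketone) | O3[C@@H]2[C@@H](C(CN(C)C)C(=O)OC)C(=O)C[C@H]3[C@@](O)(C(=O)N(C)OC)C2=O | intermediate
14 | racemic trans-diol (C1–OH exo, C5–OH endo) | O3[C@@H]2[C@@H](C(CN(C)C)C(=O)OC)C(=O)C[C@H]3[C@@](O)(C(=O)N(C)OC)[C@H]2O | intermediate
15 | trans-diol, single enantiomer as drawn | O3[C@@H]2[C@@H](C(CN(C)C)C(=O)OC)C(=O)C[C@H]3[C@@](O)(C(=O)N(C)OC)[C@H]2O | intermediate
16 | ring-opened hydroxy enone ester (C6–OH, C8 ketone, C9=C10, open methyl ester) | O[C@@H]2[C@@H](C(CN(C)C)C(=O)OC)C(=O)C=C[C@@](O)(C(=O)N(C)OC)[C@H]2O | intermediate (not isolated)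
17 | enone lactone (trans-fused γ-lactone, C8 ketone, C9=C10, C1–OH, C5–OH) | CN(C)CC1C(=O)O[C@@H]2[C@@H]1C(=O)C=C[C@@](O)(C(=O)N(C)OC)[C@H]2O | intermediate
18 | angelic acid, (Z)-2-methylbut-2-enoic acid | C/C=C(/C)C(=O)O | starting material
19 | C5 angelate of 17 | CN(C)CC1C(=O)O[C@@H]2[C@@H]1C(=O)C=C[C@@](O)(C(=O)N(C)OC)[C@H]2OC(=O)/C(C)=C\C | intermediate
20 | C10-methyl ketone (methyl cis to C1–OH) | CN(C)CC1C(=O)O[C@@H]2[C@@H]1C(=O)C[C@H](C)[C@@](O)(C(=O)N(C)OC)[C@H]2OC(=O)/C(C)=C\C | intermediate
21 | C8 alcohol (OH cis to C11) | CN(C)CC1C(=O)O[C@@H]2[C@@H]1[C@@H](O)C[C@H](C)[C@@](O)(C(=O)N(C)OC)[C@H]2OC(=O)/C(C)=C\C | intermediate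
22 | C2 aldehyde | CN(C)CC1C(=O)O[C@@H]2[C@@H]1[C@@H](O)C[C@H](C)[C@@](O)(C=O)[C@H]2OC(=O)/C(C)=C\C | intermediate
23 | (E)-1-bromoprop-1-ene | C/C=C/Br | starting material
24 | allylic alcohol (C2 epimers) | CN(C)CC1C(=O)O[C@@H]2[C@@H]1[C@@H](O)C[C@H](C)[C@@](O)(C(O)/C=C/C)[C@H]2OC(=O)/C(C)=C\C | intermediate
25 | (E)-enone with C11 dimethylaminomethyl group | CN(C)CC1C(=O)O[C@@H]2[C@@H]1[C@@H](O)C[C@H](C)[C@@](O)(C(=O)/C=C/C)[C@H]2OC(=O)/C(C)=C\C | intermediate
26 | trimethylammonium iodide of 25 | C[N+](C)(C)CC1C(=O)O[C@@H]2[C@@H]1[C@@H](O)C[C@H](C)[C@@](O)(C(=O)/C=C/C)[C@H]2OC(=O)/C(C)=C\C.[I-] | intermediate (not isolated)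
27 | CNP0206014.2 | C=C1C(=O)O[C@@H]2[C@@H]1[C@@H](O)C[C@H](C)[C@@](O)(C(=O)/C=C/C)[C@H]2OC(=O)/C(C)=C\C | target

**Count and risks**

Total step count: 17. Longest linear sequence: 16 steps (steps 2–17, from 4 to 27); step 1 is a one-step branch.

Step 10. Risk: proton transfer between the two enolate positions, or deprotonation at C7, would open the bridge at the wrong C–O bond, and the methoxide set free can epimerise C7. Fallback, from 15 back to 17: the enolate regiochemistry is fixed covalently before the bridge is opened. LiN(SiMe3)2 with Me3SiCl present at −78 °C should give the tris(trimethylsilyl) derivative F1 (C8–C9 silyl enol ether, silyl ethers on the C1 and C5 oxygens). Catalytic Me3SiOTf in CH2Cl2 at −78 °C then ionises the O–C10 bond with push from the enol ether, a Lewis acid-mediated opening known for silyl enol ethers of 8-oxabicyclo[3.2.1]octan-3-ones, to give the C6 silyl ether enone F2. TsOH in methanol removes the silyl groups and closes the lactone to 17.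

Step 12. Risk: methyl transfer that is not guided by the aluminium alkoxide (attack on the face remote from the C1 oxygen) or competing 1,2-addition. Fallback, from 19 back to 20: a silicon tether delivers the carbon. The C1 hydroxyl is silylated with (bromomethyl)chlorodimethylsilane and imidazole to the (bromomethyl)dimethylsilyl ether F3. Bu3SnH/AIBN in benzene at 80 °C generates the α-silyl radical, which adds 5-exo-trig to C10 of the enone on the face of the C1 oxygen and gives the cyclic siloxane F4. Fluoride (Bu4NF, DMF, 60 °C) cleaves Si–O and Si–C with protonation and leaves the C10 methyl group of 20.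

Step 13. Risk: poor facial selectivity of hydride attack on the conformationally mobile cycloheptanone. Fallback, from 20 back to 21: the ketone is reduced with a small hydride (NaBH4, MeOH, −40 °C), or the mixture from step 13 is used, and the C8 epimer F5 is separated. A Mitsunobu reaction (HCO2H, PPh3, diisopropyl azodicarboxylate, THF, 0 °C) inverts C8 to the inverted formate F6. KHCO3 in methanol at 0 °C cleaves the formate in the presence of lactone and angelate to give 21.

Further compounds
F1 | step 10 | tris(trimethylsilyl) derivative of 15 (C8–C9 silyl enol ether, C1 and C5 silyl ethers) | O3[C@@H]2[C@@H](C(CN(C)C)C(=O)OC)C(O[Si](C)(C)C)=C[C@H]3[C@@](O[Si](C)(C)C)(C(=O)N(C)OC)[C@H]2O[Si](C)(C)C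
F2 | step 10 | ring-opened enone with trimethylsilyl ethers on the C6, C1 and C5 oxygens | C[Si](C)(C)O[C@@H]2[C@@H](C(CN(C)C)C(=O)OC)C(=O)C=C[C@@](O[Si](C)(C)C)(C(=O)N(C)OC)[C@H]2O[Si](C)(C)C
F3 | step 12 | (bromomethyl)dimethylsilyl ether of 19 at the C1 oxygen | CN(C)CC1C(=O)O[C@@H]2[C@@H]1C(=O)C=C[C@@](O[Si](C)(C)CBr)(C(=O)N(C)OC)[C@H]2OC(=O)/C(C)=C\C
F4 | step 12 | cyclic siloxane (C10–CH2–SiMe2–O–C1 ring, C8 ketone) | CN(C)CC1C(=O)O[C@@H]2[C@@H]1C(=O)C[C@@H]3C[Si](C)(C)O[C@]3(C(=O)N(C)OC)[C@H]2OC(=O)/C(C)=C\C
F5 | step 13 | C8 epimer of 21 | CN(C)CC1C(=O)O[C@@H]2[C@@H]1[C@H](O)C[C@H](C)[C@@](O)(C(=O)N(C)OC)[C@H]2OC(=O)/C(C)=C\C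
F6 | step 13 | C8 formate of 21 | CN(C)CC1C(=O)O[C@@H]2[C@@H]1[C@@H](OC=O)C[C@H](C)[C@@](O)(C(=O)N(C)OC)[C@H]2OC(=O)/C(C)=C\C
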